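**Retrosynthetic overview**
1. Target 21 ⇐ tetra-benzyl ether 20 by one global hydrogenolysis.
2. 20 ⇐ cyclohexenone 17: the key bond is the O–CH3 bond; methylation of the ketone oxygen triggers aromatisation and decides which oxygen carries the methyl group.
3. 17 ⇐ 14 + 15 (α'-benzylation); 14 ⇐ 13 (O-benzylation of a symmetric dione); 13 ⇐ 10 + 11 (reductive C2-benzylation).
4. 10 ⇐ 5 + 6 (Michael–Claisen annulation); 5 ⇐ 3 + 4 (Wittig); 3 ⇐ 1 + 2 (Heck).
5. Ring order: the three outer benzene rings are bought; the central ring A is the only ring built, as a cyclohexane-1,3-dione in step 3, and it is aromatised in step 7.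

Assumption: the target SMILES has no stereocentre and no stereogenic double bond, so the compound is achiral and no stereocontrol is needed; sp3 stereocentres in intermediates are racemic and are erased in step 7.

**Step 1**
Reactants: 1 1-(benzyloxy)-3-iodobenzene; 2 prop-2-en-1-ol (allyl alcohol)
Product: 3 3-[3-(benzyloxy)phenyl]propanal
Conditions: Pd(OAc)2 (3 mol%), Bu4NCl, NaHCO3, DMF, 40 °C
Reagents that add atoms: none
Why: Heck arylation of an allylic alcohol under Jeffery conditions, in which the arylpalladium species adds to the terminal alkene carbon and β-hydride elimination toward the carbinol gives an enol that tautomerises to the aldehyde; no stereocentre is formed.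

**Step 2**
Reactants: 3 3-[3-(benzyloxy)phenyl]propanal; 4 1-(triphenyl-λ5-phosphanylidene)propan-2-one
Product: 5 (3E)-6-[3-(benzyloxy)phenyl]hex-3-en-2-one
Conditions: toluene, 80 °C
Reagents that add atoms: none
Why: Wittig olefination with a stabilised acetonyl ylide, which gives the E-enone selectively and avoids the self-condensation of a base-mediated aldol route.

**Step 3**
Reactants: 5 (3E)-6-[3-(benzyloxy)phenyl]hex-3-en-2-one; 6 diethyl malonate
Product: 10 5-{2-[3-(benzyloxy)phenyl]ethyl}cyclohexane-1,3-dione, via Michael adduct 7 (not isolated), via cyclic keto ester 8 (not isolated), via keto acid 9 (not isolated)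
Conditions: NaOEt, EtOH, reflux; then aq. NaOH, reflux; then aq. HCl, 80 °C
Reagents that add atoms: none
Why: classical Michael addition, intramolecular Claisen condensation, saponification and decarboxylation to a 5-substituted cyclohexane-1,3-dione; the product is symmetric and has no stereocentre.

**Step 4**
Reactants: 10 5-{2-[3-(benzyloxy)phenyl]ethyl}cyclohexane-1,3-dione; 11 4-(benzyloxy)benzaldehyde
Product: 13 2-[4-(benzyloxy)benzyl]-5-{2-[3-(benzyloxy)phenyl]ethyl}cyclohexane-1,3-dione, via arylidene dione 12 (not isolated)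
Conditions: Hantzsch ester (diethyl 2,6-dimethyl-1,4-dihydropyridine-3,5-dicarboxylate), L-proline (20 mol%), CH2Cl2, rt
Reagents that add atoms: none
Why: organocatalytic three-component reductive alkylation (Knoevenagel condensation, then conjugate hydride transfer from the Hantzsch ester), which gives clean C2-monoalkylation without O-alkylation or dialkylation; no fixed stereocentre results because the dione enolises.

**Step 5**
Reactants: 13 2-[4-(benzyloxy)benzyl]-5-{2-[3-(benzyloxy)phenyl]ethyl}cyclohexane-1,3-dione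
Product: 14 3-(benzyloxy)-2-[4-(benzyloxy)benzyl]-5-{2-[3-(benzyloxy)phenyl]ethyl}cyclohex-2-en-1-one
Conditions: BnOH, p-TsOH·H2O (5 mol%), toluene, reflux, Dean–Stark
Reagents that add atoms: benzyl alcohol, OCc1ccccc1
Why: acid-catalysed enol etherification to a vinylogous ester; the two carbonyl groups of 13 are equivalent by symmetry, so only one constitutional isomer can form, and C5 becomes a racemic stereocentre.

**Step 6**
Reactants: 14 3-(benzyloxy)-2-[4-(benzyloxy)benzyl]-5-{2-[3-(benzyloxy)phenyl]ethyl}cyclohex-2-en-1-one; 15 1-(benzyloxy)-4-(bromomethyl)benzene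
Product: 17 3-(benzyloxy)-2,6-bis[4-(benzyloxy)benzyl]-5-{2-[3-(benzyloxy)phenyl]ethyl}cyclohex-2-en-1-one, via lithium enolate 16 (not isolated)
Conditions: LiN(iPr)2, THF, −78 °C; then 15, −78 → 0 °C
Reagents that add atoms: none
Why: Stork–Danheiser kinetic α'-alkylation of a vinylogous ester, which places the second benzyl group next to the ketone so that the ketone carbon is flanked by both benzyl groups; the new C6 centre forms mainly trans to the C5 chain (racemic) and both sp3 centres are erased in step 7.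

**Step 7**
Reactants: 17 3-(benzyloxy)-2,6-bis[4-(benzyloxy)benzyl]-5-{2-[3-(benzyloxy)phenyl]ethyl}cyclohex-2-en-1-one
Product: 20 1-(benzyloxy)-2,4-bis[4-(benzyloxy)benzyl]-5-{2-[3-(benzyloxy)phenyl]ethyl}-3-methoxybenzene, via methoxycyclohexenylium salt 18 (not isolated), via dialkoxycyclohexadiene 19 (not isolated)
Conditions: Me3OBF4, CH2Cl2, 0 °C; then KN(SiMe3)2, THF, −78 °C; then DDQ, −78 → 0 °C
Reagents that add atoms: trimethyloxonium tetrafluoroborate, C[O+](C)C.F[B-](F)(F)F
Why: Proposed new method: an O-methylation-triggered dehydrogenative aromatisation in which Me3OBF4 alkylates the carbonyl oxygen of the vinylogous ester (its only strongly nucleophilic site, so C-methylation cannot compete) to give the 1-methoxy-3-benzyloxycyclohexenylium salt 18, KN(SiMe3)2 removes an α-proton (C4 or C6, both convergent) to give diene 19, and DDQ abstracts the C5 hydride to a doubly alkoxy-stabilised arenium ion that loses a proton, so the methyl group ends up on the oxygen flanked by both benzyl groups while the other oxygen stays benzyl-protected; the closest known reactions are Meerwein O-alkylation of vinylogous esters to 1,3-dialkoxycyclohexenylium salts, deprotonation of oxocarbenium ions to enol ethers, DDQ aromatisation of alkoxycyclohexadienes and the iodine/methanol conversion of cyclohexenones into anisoles, which have not been merged to turn a vinylogous ester into an unsymmetrical resorcinol diether.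

**Step 8**
Reactants: 20 1-(benzyloxy)-2,4-bis[4-(benzyloxy)benzyl]-5-{2-[3-(benzyloxy)phenyl]ethyl}-3-methoxybenzene
Product: 21 Bulbocodin C (2,4-bis(4-hydroxybenzyl)-5-[2-(3-hydroxyphenyl)ethyl]-3-methoxyphenol)
Conditions: H2 (1 atm), 10% Pd/C, THF/MeOH, rt
Reagents that add atoms: none
Why: catalytic hydrogenolysis cleaves all four aryl benzyl ethers at once, while the diarylmethane C–C bonds, the aryl methyl ether and the arenes are inert under these conditions.

**Compound list**
1 | 1-(benzyloxy)-3-iodobenzene | Ic1cccc(OCc2ccccc2)c1 | starting material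
2 | prop-2-en-1-ol (allyl alcohol) | C=CCO | starting material
3 | 3-[3-(benzyloxy)phenyl]propanal | O=CCCc1cccc(OCc2ccccc2)c1 | intermediate
4 | 1-(triphenyl-λ5-phosphanylidene)propan-2-one | CC(=O)C=P(c1ccccc1)(c1ccccc1)c1ccccc1 | starting material
5 | (3E)-6-[3-(benzyloxy)phenyl]hex-3-en-2-one | CC(=O)/C=C/CCc1cccc(OCc2ccccc2)c1 | intermediate
6 | diethyl malonate | CCOC(=O)CC(=O)OCC | starting material
7 | diethyl 2-{1-[3-(benzyloxy)phenyl]-5-oxohexan-3-yl}propanedioate (racemic; Michael adduct; not isolated) | CCOC(=O)C(C(=O)OCC)C(CCc1cccc(OCc2ccccc2)c1)CC(C)=O | intermediate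
8 | ethyl 2-{2-[3-(benzyloxy)phenyl]ethyl}-4,6-dioxocyclohexane-1-carboxylate (racemic; present as its sodium enolate; not isolated) | CCOC(=O)C1C(CCc2cccc(OCc3ccccc3)c2)CC(=O)CC1=O | intermediate
9 | 2-{2-[3-(benzyloxy)phenyl]ethyl}-4,6-dioxocyclohexane-1-carboxylic acid (racemic; not isolated) | OC(=O)C1C(CCc2cccc(OCc3ccccc3)c2)CC(=O)CC1=O | intermediate
10 | 5-{2-[3-(benzyloxy)phenyl]ethyl}cyclohexane-1,3-dione (achiral) | O=C1CC(=O)CC(CCc2cccc(OCc3ccccc3)c2)C1 | intermediate
11 | 4-(benzyloxy)benzaldehyde | O=Cc1ccc(OCc2ccccc2)cc1 | starting material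
12 | 2-[4-(benzyloxy)benzylidene]-5-{2-[3-(benzyloxy)phenyl]ethyl}cyclohexane-1,3-dione (not isolated) | O=C1CC(CCc2cccc(OCc3ccccc3)c2)CC(=O)C1=Cc1ccc(OCc2ccccc2)cc1 | intermediate
13 | 2-[4-(benzyloxy)benzyl]-5-{2-[3-(benzyloxy)phenyl]ethyl}cyclohexane-1,3-dione (mainly the enol tautomer; no fixed stereocentre) | O=C1CC(CCc2cccc(OCc3ccccc3)c2)CC(=O)C1Cc1ccc(OCc2ccccc2)cc1 | intermediate
14 | 3-(benzyloxy)-2-[4-(benzyloxy)benzyl]-5-{2-[3-(benzyloxy)phenyl]ethyl}cyclohex-2-en-1-one (racemic at C5) | O=C1CC(CCc2cccc(OCc3ccccc3)c2)CC(OCc2ccccc2)=C1Cc1ccc(OCc2ccccc2)cc1 | intermediate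
15 | 1-(benzyloxy)-4-(bromomethyl)benzene | BrCc1ccc(OCc2ccccc2)cc1 | starting material
16 | lithium 5-(benzyloxy)-6-[4-(benzyloxy)benzyl]-3-{2-[3-(benzyloxy)phenyl]ethyl}cyclohexa-1,5-dien-1-olate (kinetic enolate of 14; racemic; not isolated) | [Li+].[O-]C1=CC(CCc2cccc(OCc3ccccc3)c2)CC(OCc2ccccc2)=C1Cc1ccc(OCc2ccccc2)cc1 | intermediate
17 | 3-(benzyloxy)-2,6-bis[4-(benzyloxy)benzyl]-5-{2-[3-(benzyloxy)phenyl]ethyl}cyclohex-2-en-1-one (racemic; mainly 5,6-trans; diastereomer mixture usable) | O=C1C(Cc2ccc(OCc3ccccc3)cc2)=C(OCc2ccccc2)CC(CCc2cccc(OCc3ccccc3)c2)C1Cc1ccc(OCc2ccccc2)cc1 | intermediate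
18 | 3-(benzyloxy)-2,6-bis[4-(benzyloxy)benzyl]-5-{2-[3-(benzyloxy)phenyl]ethyl}-1-methoxycyclohex-2-en-1-ylium tetrafluoroborate (racemic; not isolated) | C[O+]=C1C(Cc2ccc(OCc3ccccc3)cc2)=C(OCc2ccccc2)CC(CCc2cccc(OCc3ccccc3)c2)C1Cc1ccc(OCc2ccccc2)cc1.F[B-](F)(F)F | intermediate
19 | 2-(benzyloxy)-3,5-bis[4-(benzyloxy)benzyl]-6-{2-[3-(benzyloxy)phenyl]ethyl}-4-methoxycyclohexa-1,3-diene (racemic; not isolated; the regioisomeric diene from C6 deprotonation gives the same arene) | COC1=C(Cc2ccc(OCc3ccccc3)cc2)C(OCc2ccccc2)=CC(CCc2cccc(OCc3ccccc3)c2)C1Cc1ccc(OCc2ccccc2)cc1 | intermediate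
20 | 1-(benzyloxy)-2,4-bis[4-(benzyloxy)benzyl]-5-{2-[3-(benzyloxy)phenyl]ethyl}-3-methoxybenzene (achiral) | COc1c(Cc2ccc(OCc3ccccc3)cc2)c(OCc2ccccc2)cc(CCc2cccc(OCc3ccccc3)c2)c1Cc1ccc(OCc2ccccc2)cc1 | intermediate
21 | Bulbocodin C, 2,4-bis(4-hydroxybenzyl)-5-[2-(3-hydroxyphenyl)ethyl]-3-methoxyphenol (achiral) | COc1c(Cc2ccc(O)cc2)c(O)cc(CCc2cccc(O)c2)c1Cc1ccc(O)cc1 | target

**Step count and risks**
Total steps: 8. Longest linear sequence: 8 (fully linear).

Three steps most likely to fail:

Step 7 (the proposed new step). The risks are loss of the benzyl group from cation 18 (which would scramble the two oxygens), Friedel–Crafts benzyl transfer to the electron-rich rings, and over-oxidation of the diarylmethane positions by DDQ. The fallback uses known chemistry only; it sets out from 17 and comes back at 20. Treatment of 17 with LiN(iPr)2 and Me3SiCl gives the silyl dienol ether 4-(benzyloxy)-1,3-bis[4-(benzyloxy)benzyl]-6-{2-[3-(benzyloxy)phenyl]ethyl}-2-(trimethylsilyloxy)cyclohexa-1,3-diene F1. Saegusa–Ito oxidation of this with Pd(OAc)2 in MeCN gives, after tautomerisation, 3-(benzyloxy)-2,6-bis[4-(benzyloxy)benzyl]-5-{2-[3-(benzyloxy)phenyl]ethyl}phenol F2. Williamson methylation of the phenol (MeI, K2CO3, DMF) then gives 20; here the aromatic ring is made first and the C–O bond is formed afterwards on the phenol.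

Step 6. The risks are slow alkylation of the hindered enolate, dialkylation and proton transfer. The fallback sets out from 14 and comes back at 17, replacing alkylation by aldol condensation and conjugate reduction. Lithium enolate 16 is added to aldehyde 11 to give the aldol 3-(benzyloxy)-2-[4-(benzyloxy)benzyl]-6-{[4-(benzyloxy)phenyl](hydroxy)methyl}-5-{2-[3-(benzyloxy)phenyl]ethyl}cyclohex-2-en-1-one F3. Acid-catalysed dehydration (cat. p-TsOH, toluene, 60 °C) gives (6E)-3-(benzyloxy)-2-[4-(benzyloxy)benzyl]-6-[4-(benzyloxy)benzylidene]-5-{2-[3-(benzyloxy)phenyl]ethyl}cyclohex-2-en-1-one F4. Chemoselective 1,4-reduction of the exocyclic enone with [(Ph3P)CuH]6 in THF then gives 17.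

Step 3. The risks are self-condensation or retro-Michael reaction of the aliphatic enone and incomplete decarboxylation. The fallback sets out from 3 and comes back at 8, using the acetoacetate/enoate variant of the dione synthesis. Horner–Wadsworth–Emmons olefination of 3 (triethyl phosphonoacetate, NaH, THF) gives ethyl (2E)-5-[3-(benzyloxy)phenyl]pent-2-enoate F5. Michael addition of ethyl acetoacetate (NaOEt, EtOH, reflux) gives diethyl 2-acetyl-3-{2-[3-(benzyloxy)phenyl]ethyl}pentanedioate F6, which closes in the same flask by Claisen condensation to 8. Saponification and decarboxylation as in step 3 then give 10.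

**Further compounds**
F1 | step 7 | 4-(benzyloxy)-1,3-bis[4-(benzyloxy)benzyl]-6-{2-[3-(benzyloxy)phenyl]ethyl}-2-(trimethylsilyloxy)cyclohexa-1,3-diene (racemic) | C[Si](C)(C)OC1=C(Cc2ccc(OCc3ccccc3)cc2)C(CCc2cccc(OCc3ccccc3)c2)CC(OCc2ccccc2)=C1Cc1ccc(OCc2ccccc2)cc1
F2 | step 7 | 3-(benzyloxy)-2,6-bis[4-(benzyloxy)benzyl]-5-{2-[3-(benzyloxy)phenyl]ethyl}phenol | Oc1c(Cc2ccc(OCc3ccccc3)cc2)c(OCc2ccccc2)cc(CCc2cccc(OCc3ccccc3)c2)c1Cc1ccc(OCc2ccccc2)cc1
F3 | step 6 | 3-(benzyloxy)-2-[4-(benzyloxy)benzyl]-6-{[4-(benzyloxy)phenyl](hydroxy)methyl}-5-{2-[3-(benzyloxy)phenyl]ethyl}cyclohex-2-en-1-one (racemic diastereomer mixture) | O=C1C(Cc2ccc(OCc3ccccc3)cc2)=C(OCc2ccccc2)CC(CCc2cccc(OCc3ccccc3)c2)C1C(O)c1ccc(OCc2ccccc2)cc1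
F4 | step 6 | (6E)-3-(benzyloxy)-2-[4-(benzyloxy)benzyl]-6-[4-(benzyloxy)benzylidene]-5-{2-[3-(benzyloxy)phenyl]ethyl}cyclohex-2-en-1-one (racemic) | O=C1C(Cc2ccc(OCc3ccccc3)cc2)=C(OCc2ccccc2)CC(CCc2cccc(OCc3ccccc3)c2)/C1=C\c1ccc(OCc2ccccc2)cc1
F5 | step 3 | ethyl (2E)-5-[3-(benzyloxy)phenyl]pent-2-enoate | CCOC(=O)/C=C/CCc1cccc(OCc2ccccc2)c1
F6 | step 3 | diethyl 2-acetyl-3-{2-[3-(benzyloxy)phenyl]ethyl}pentanedioate (racemic diastereomer mixture) | CCOC(=O)CC(CCc1cccc(OCc2ccccc2)c1)C(C(C)=O)C(=O)OCC
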